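The readings come from a simulation with constants of no real substance, and the scatter is random.

Beware of pricing a catalyst charge in points of product, as if a second charge must repeat the first. Reckon with the fraction left.

| setting | green | violet | flask |
|---|---|---|---|
| starting material | 0.020 M | 0.010 M | 0.020 M |
| protic impurity | 4 mM | 4 mM | 4.00 mM |
| free catalyst | 2.5 mol% | 2.5 mol% | 2.5 mol% |
| temperature | 70 °C | 65 °C | 70 °C |
| remark | the very flask that is asked about, followed so far | run made earlier |  |
| time |  |  | 4.0 d |

- green (time / h: product / %): 5.00: 14; 8.00: 16; 10.0: 23; 15.0: 28; 25.0: 32; 40.0: 42; 60.0: 40
- violet (time / h: product / %): 2.00: 1; 5.00: 8; 10.0: 13; 15.0: 16; 20.0: 21; 30.0: 23; 40.0: 27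

(scatter of a reading: 2 percentage points)

- north: at 4.0 d take out 90 % of the product then present, then wait 8.0 d
- east: change nothing and wait 8.0 d more
- north-west: at 4.0 d raise the temperature by 10 K, then wait 8.0 d
- north-east: at 4.0 d add free catalyst, 100 % of the amount charged, then wait 8.0 d

* product, in percent of the starting material first charged, at 4.0 d
* the remedy with the largest gain of product, or "none" below 2 percentage points (north / east / north-west / north-east / none)
* product present, with what was taken out counted in, in percent of the starting material first charged, after north-west
* product present, with what was taken out counted in, in percent of the starting material first charged, after north-east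

- a species is counted by the starting material in it: one spent catalyst B counts as two
- removed product is counted in
- the analysis behind the earlier runs scatters by 2 percentage points, standard deviation
- steps thought possible: starting material + protic impurity -> quenched substrate; starting material + catalyst intermediate -> spent catalyst B; free catalyst -> spent catalyst A; starting material + free catalyst -> catalyst intermediate; catalyst intermediate <-> free catalyst + product
- additions bring no volume worth counting

Take the rate in the green flask. Over the first 5.00 h product comes at 0.0280 h⁻¹ as a fraction of the charge, and between 15.0 h and 40.0 h at 0.00560 h⁻¹, so the rate has fallen by a factor 5.00. Part of that is material running down. Count the protic impurity's share as lost, one starting material for each, and 80.0 % of the charge stays open to the catalyst. Between those two windows the open part shrinks by a factor 1.62. The remaining factor, 3.08, is larger, and I lay it to the catalyst. The last two green readings average 41.0 % and differ by 2 percentage points against a scatter of 2 points, so I read a plateau there, with 39.0 % of the charge open by this count.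

Now add up the slowing. If the rate is open material times working catalyst, then rate over open material follows the catalyst, so a charge whose life does not depend on what it meets multiplies the open material by a constant factor. Read off the green readings, that factor is 0.488, about half. Call the fraction of open starting material that outlasts one charge the dose survival. My own reckoning is therefore 41.0 % at 4.0 d, and for north-east 61.0 %, a gain of 20 points.

The forecast gives 41 % (38 % to 45 %), picks north-east, and puts north-west at 42 % (39 % to 47 %) and north-east at 66 % (55 % to 74 %), on the ground that “A fresh catalyst dose could give about 16 more turnovers”. Its north-east figure stands above mine.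

The simulation gives 41.5 %, picks north-east, and yields 41.9 % after north-west and 58.9 % after north-east.

    starting material + protic impurity → quenched substrate (k = 4.08 L mol⁻¹ h⁻¹, Ea = 67.0 kJ mol⁻¹)
    starting material + catalyst intermediate → spent catalyst B (k = 10.2 L mol⁻¹ h⁻¹, Ea = 75.0 kJ mol⁻¹)
    free catalyst → spent catalyst A (k = 0.00913 h⁻¹, Ea = 106 kJ mol⁻¹)
    starting material + free catalyst → catalyst intermediate (k = 88.4 L mol⁻¹ h⁻¹, Ea = 72.0 kJ mol⁻¹)
    catalyst intermediate ⇌ free catalyst + product (K = 0.0110 M, k = 30.2 h⁻¹, Ea = 101 kJ mol⁻¹, ΔH = −21.0 kJ mol⁻¹)
    (constants at 70 °C)

Measured on the open material, the second charge in the asked flask left a dose survival of 0.548, against the 0.488 read from green. A neighbour charged with 4.2 mol% of free catalyst holds 1.68 charges, so the green dose survival raised to that power gives the part of the open material left, and the product reckoned from that part is 56.1 %. At 4.0 d that neighbour stands at 54.0 % product, with 20.5 % starting material.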